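**Retrosynthetic overview**
1. Target 19 ⇐ acid-triggered reorganisation of (+)-lariciresinol 9'-O-p-coumarate 18 (2-aryl-tetrahydrofuran → aryltetralin). The C–C ring closure frees the C9–OH, so the two CH2O groups are told apart without protecting groups.
2. 18 ⇐ Mitsunobu esterification of (+)-lariciresinol 14 with p-coumaric acid 17 (Heck reaction of 4-iodophenol and acrylic acid).
3. 14 ⇐ reduction and cycloetherification of the trans aldol adduct 12, made from (R)-β-vanillyl-γ-butyrolactone 11 and O-pivaloylvanillin 6 (guaiacol + glyoxylic acid).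
4. 11 ⇐ Friedel–Crafts acylation of guaiacol with (R)-paraconic acid 8, then deoxygenation. 8 ⇐ key step: catalytic enantioselective Baeyer–Villiger ring expansion (cyclobutanone → γ-lactone, C→O 1,2-shift) of 3-oxocyclobutanecarboxylic acid 7. This sets C8; C8' and C7' follow by substrate control.
5. Ring order: γ-butyrolactone (step 4) → tetrahydrofuran (step 8) → tetralin carbocycle (step 11). The aromatic rings come from catechol (via guaiacol) and 4-iodophenol.

Assumption: lignan numbering is used for positions (C7/C8/C9 = benzyl half, C7'/C8'/C9' = aryl-bearing half of the target); simple reagents (MeI, PivCl, H2O2) are not numbered.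

**Route**

Step 1
Reactants: 1 catechol
Product: 2 guaiacol (2-methoxyphenol)
Conditions: MeI (1.0 equiv), K2CO3 (1.0 equiv), acetone, reflux; distil
Reagents that add atoms: methyl iodide, CI
Why: Williamson mono-O-methylation (SN2), in which one equivalent of MeI favours the mono-ether, which is separated from catechol and veratrole by distillation.

Step 2
Reactants: 2 guaiacol; 3 glyoxylic acid
Product: 5 vanillin, via 4-hydroxy-3-methoxymandelic acid 4 (not isolated)
Conditions: 50% aq. glyoxylic acid, NaOH, H2O, 30 °C; then cat. CuSO4, air, NaOH, 95 °C; H2SO4 to pH 3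
Reagents that add atoms: none
Why: para-selective electrophilic hydroxyalkylation of the phenolate followed by copper-catalysed aerobic oxidative decarboxylation of the mandelic acid (the industrial guaiacol–glyoxylic acid vanillin process).

Step 3
Reactants: 5 vanillin
Product: 6 4-formyl-2-methoxyphenyl pivalate
Conditions: PivCl, Et3N, cat. DMAP, CH2Cl2, 0 °C→rt
Reagents that add atoms: pivaloyl chloride, CC(C)(C)C(=O)Cl
Why: O-acylation of the phenol, giving a hindered ester that keeps the aldehyde electrophilic, resists the enolate at −78 °C and is removed by LiAlH4 in step 8 without an extra step.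

Step 4
Reactants: 7 3-oxocyclobutane-1-carboxylic acid
Product: 8 (R)-paraconic acid [(R)-5-oxotetrahydrofuran-3-carboxylic acid]
Conditions: 3,3'-bis(2,4,6-triisopropylphenyl)-H8-BINOL phosphoric acid (10 mol%), 30% aq. H2O2 (1.5 equiv), CHCl3, −40 °C; recrystallise
Reagents that add atoms: hydrogen peroxide, OO
Why: Proposed new method: chiral-phosphoric-acid/H2O2 Baeyer–Villiger desymmetrisation is established for 3-aryl-, 3-benzyl- and 3-alkylcyclobutanones but, to my knowledge, not for a 3-carboxycyclobutanone; the acid activates C=O and H2O2 bifunctionally (P–OH···O=C, P=O···HOO), the Criegee adduct collapses by 1,2-shift of the one enantiotopic ring CH2 that lies antiperiplanar to the O–O bond in the chiral pocket (ring expansion 4 → 5), and the substrate CO2H is expected to give a second hydrogen bond to the phosphate that fixes the ring orientation and so sets the C8 stereocentre; closest known reaction: Brønsted-acid-catalysed asymmetric Baeyer–Villiger oxidation of 3-substituted cyclobutanones.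

Step 5
Reactants: 8 (R)-paraconic acid; 2 guaiacol
Product: 10 (R)-4-(4-hydroxy-3-methoxybenzoyl)dihydrofuran-2(3H)-one, via (R)-paraconyl chloride 9 (not isolated)
Conditions: (COCl)2, cat. DMF, CH2Cl2, 0 °C→rt, evaporate; then 2 (1.1 equiv), TfOH, 0 °C→rt, 2 h
Reagents that add atoms: oxalyl chloride, ClC(=O)C(=O)Cl (gives only the Cl of 9; none of its atoms stay in 10)
Why: Friedel–Crafts acylation (O-acylation, then Fries-type C-acylation in TfOH) para to the free OH, the stronger donor, a sequence that α-stereogenic acyl chlorides such as N-protected amino acid chlorides are known to survive without loss of configuration.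

Step 6
Reactants: 10 (R)-4-(4-hydroxy-3-methoxybenzoyl)dihydrofuran-2(3H)-one
Product: 11 (R)-4-(4-hydroxy-3-methoxybenzyl)dihydrofuran-2(3H)-one
Conditions: Et3SiH (3 equiv), TFA, rt
Reagents that add atoms: none
Why: ionic hydrogenation of the p-hydroxyaryl ketone through the benzylic cation, which leaves the lactone and the adjacent stereocentre untouched (C8 stays R).

Step 7
Reactants: 11 (R)-4-(4-hydroxy-3-methoxybenzyl)dihydrofuran-2(3H)-one; 6 4-formyl-2-methoxyphenyl pivalate
Product: 12 4-{hydroxy[(3S,4R)-4-(4-hydroxy-3-methoxybenzyl)-2-oxotetrahydrofuran-3-yl]methyl}-2-methoxyphenyl pivalate (3,4-trans; both carbinol epimers)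
Conditions: LDA (2.1 equiv), THF, −78 °C; then 6, −78 °C; sat. aq. NH4Cl
Reagents that add atoms: none
Why: lithium enolate aldol addition in which the aldehyde approaches anti to the C4 benzyl group, giving the 3,4-trans lactone and so fixing C8', while the carbinol centre forms as a mixture that is erased later.

Step 8
Reactants: 12 trans aldol lactone
Product: 14 (+)-lariciresinol, via 7'-hydroxysecoisolariciresinol 13 (not isolated)
Conditions: LiAlH4 (5 equiv), THF, 0 °C→rt; then 2 M aq. HCl to pH 1–2, rt, 1–2 h
Reagents that add atoms: none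
Why: hydride reduction of lactone and pivalate, then acid-catalysed SN1 cycloetherification in which the p-hydroxybenzyl cation is captured 5-exo by the C9 hydroxyl (the only one that can close a five-membered ring), giving the 2,3-trans tetrahydrofuran and leaving C9'–OH as the only aliphatic OH.

Step 9
Reactants: 15 4-iodophenol; 16 acrylic acid
Product: 17 (E)-p-coumaric acid
Conditions: Pd(OAc)2 (1 mol%), Et3N, MeCN/H2O, 80 °C; HCl
Reagents that add atoms: none
Why: Mizoroki–Heck reaction, in which syn insertion and syn β-hydride elimination give the E-alkene.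

Step 10
Reactants: 14 (+)-lariciresinol; 17 (E)-p-coumaric acid
Product: 18 (+)-lariciresinol 9'-O-(E)-p-coumarate
Conditions: PPh3 (1.3 equiv), DIAD (1.3 equiv), THF, 0 °C→rt
Reagents that add atoms: none
Why: Mitsunobu esterification, in which only the carboxylic acid (pKa ≈ 4.5) is acidic enough to act as pronucleophile, so the single primary alcohol is esterified in the presence of the free phenols and no stereocentre is touched.

Step 11
Reactants: 18 (+)-lariciresinol 9'-O-(E)-p-coumarate
Product: 19 target, [(1S,2R,3R)-7-hydroxy-1-(4-hydroxy-3-methoxyphenyl)-3-(hydroxymethyl)-6-methoxy-1,2,3,4-tetrahydronaphthalen-2-yl]methyl (E)-3-(4-hydroxyphenyl)acrylate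
Conditions: TFA/CH2Cl2 (1:9), 0.01 M, 0 °C→rt
Reagents that add atoms: none
Why: acid-mediated skeletal rearrangement of the 2-aryl-tetrahydrofuran to the aryltetralin, by ionisation of the benzylic C7'–O bond and intramolecular Friedel–Crafts closure para to OMe (directly, or by ipso attack para to OH and a dienone–phenol 1,2-shift), with the aryl group entering trans to the C2 substituent to set C1 as S and the C9 hydroxyl released.

**Compound list**
1 | catechol | Oc1ccccc1O | starting material
2 | guaiacol (2-methoxyphenol) | COc1ccccc1O | intermediate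
3 | glyoxylic acid | O=CC(=O)O | starting material
4 | 4-hydroxy-3-methoxymandelic acid (racemic) | COc1cc(C(O)C(=O)O)ccc1O | intermediate (not isolated)
5 | vanillin | COc1cc(C=O)ccc1O | intermediate
6 | 4-formyl-2-methoxyphenyl pivalate | COc1cc(C=O)ccc1OC(=O)C(C)(C)C | intermediate
7 | 3-oxocyclobutane-1-carboxylic acid | O=C1CC(C(=O)O)C1 | starting material
8 | (R)-5-oxotetrahydrofuran-3-carboxylic acid, (R)-paraconic acid | O=C1C[C@@H](C(=O)O)CO1 | intermediate
9 | (R)-5-oxotetrahydrofuran-3-carbonyl chloride, (R)-paraconyl chloride | O=C1C[C@@H](C(Cl)=O)CO1 | intermediate (not isolated)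
10 | (R)-4-(4-hydroxy-3-methoxybenzoyl)dihydrofuran-2(3H)-one | O=C1C[C@@H](C(=O)c2ccc(O)c(OC)c2)CO1 | intermediate
11 | (R)-4-(4-hydroxy-3-methoxybenzyl)dihydrofuran-2(3H)-one | O=C1C[C@@H](Cc2ccc(O)c(OC)c2)CO1 | intermediate
12 | 4-{hydroxy[(3S,4R)-4-(4-hydroxy-3-methoxybenzyl)-2-oxotetrahydrofuran-3-yl]methyl}-2-methoxyphenyl pivalate (carbinol carbon: both epimers) | O=C1OC[C@H](Cc2ccc(O)c(OC)c2)[C@H]1C(O)c1ccc(OC(=O)C(C)(C)C)c(OC)c1 | intermediate
13 | (2R,3R)-2-[hydroxy(4-hydroxy-3-methoxyphenyl)methyl]-3-(4-hydroxy-3-methoxybenzyl)butane-1,4-diol, 7'-hydroxysecoisolariciresinol (carbinol carbon: both epimers) | OC[C@H](Cc1ccc(O)c(OC)c1)[C@H](CO)C(O)c1ccc(O)c(OC)c1 | intermediate (not isolated)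
14 | (+)-lariciresinol, (2S,3R,4R)-2-(4-hydroxy-3-methoxyphenyl)-4-(4-hydroxy-3-methoxybenzyl)-3-(hydroxymethyl)tetrahydrofuran | OC[C@H]1[C@@H](Cc2ccc(O)c(OC)c2)CO[C@@H]1c1ccc(O)c(OC)c1 | intermediate
15 | 4-iodophenol | Oc1ccc(I)cc1 | starting material
16 | acrylic acid | C=CC(=O)O | starting material
17 | (E)-p-coumaric acid | O=C(O)/C=C/c1ccc(O)cc1 | intermediate
18 | [(2S,3R,4R)-2-(4-hydroxy-3-methoxyphenyl)-4-(4-hydroxy-3-methoxybenzyl)tetrahydrofuran-3-yl]methyl (E)-3-(4-hydroxyphenyl)acrylate | O=C(/C=C/c1ccc(O)cc1)OC[C@H]1[C@@H](Cc2ccc(O)c(OC)c2)CO[C@@H]1c1ccc(O)c(OC)c1 | intermediate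
19 | [(1S,2R,3R)-7-hydroxy-1-(4-hydroxy-3-methoxyphenyl)-3-(hydroxymethyl)-6-methoxy-1,2,3,4-tetrahydronaphthalen-2-yl]methyl (E)-3-(4-hydroxyphenyl)acrylate | COc1cc([C@H]2c3cc(O)c(OC)cc3C[C@@H](CO)[C@@H]2COC(=O)/C=C/c2ccc(O)cc2)ccc1O | target

**Totals and risks**

Total step count: 11. Longest linear sequence: 7 steps (7 → 8 → 10 → 11 → 12 → 14 → 18 → 19).

Three steps most likely to fail:

Step 4 (the new reaction). The risks are low ee from the uncatalysed background oxidation or weak discrimination by the small CO2H group; the catalyst antipode that gives (R)-8 must also be identified on the first run by rotation against known paraconic acid. Fallback with known chemistry: from 7, uncatalysed Baeyer–Villiger oxidation (30% H2O2, AcOH, rt) gives racemic paraconic acid F1. Classical resolution by crystallising its salt with 1-phenylethylamine (whichever enantiomer forms the less soluble salt with the (R)-acid) from ethanol gives 1-phenylethylammonium (R)-paraconate F2. Aqueous HCl then returns the route to 8.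

Step 5. The risks are acylation para to OMe instead of para to OH, an incomplete Fries stage, or erosion of ee at the α-keto stereocentre. Fallback that avoids both the electrophilic substitution and the ketone: from 8, BH3·SMe2 (THF, 0 °C; the lactone is untouched) gives (S)-4-(hydroxymethyl)dihydrofuran-2(3H)-one F3, and I2/PPh3/imidazole converts it into (R)-4-(iodomethyl)dihydrofuran-2(3H)-one F4. Guaiacol 2 is brominated para to OH (NBS, MeCN, 0 °C) to 4-bromo-2-methoxyphenol F5. Nickel-catalysed reductive cross-electrophile coupling of F4 with F5 (NiBr2·glyme, 4,4'-di-tert-butyl-2,2'-bipyridine, Zn, NaI, DMA, 60 °C) gives 11 directly, so steps 5 and 6 are both replaced and the route is rejoined at 11.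

Step 10. The risk is O-alkylation of one of the phenols of 14 or of the coumaric acid phenol under Mitsunobu conditions. Fallback that builds the cinnamate C=C on the substrate instead of bringing it in: from 14, immobilised Candida antarctica lipase B with vinyl acrylate (2-MeTHF, 40 °C) acylates only the aliphatic C9'–OH to give lariciresinol 9'-acrylate F6. A Heck reaction of F6 with 4-iodophenol 15 (Pd(OAc)2, Et3N, DMF, 80 °C) gives 18, where the route continues; step 9 is then not needed.

**Further compounds**
F1 | step 4 | racemic 5-oxotetrahydrofuran-3-carboxylic acid (rac-paraconic acid) | O=C1CC(C(=O)O)CO1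
F2 | step 4 | 1-phenylethylammonium (R)-5-oxotetrahydrofuran-3-carboxylate (amine: one enantiomer, drawn without its configuration) | CC([NH3+])c1ccccc1.O=C1C[C@@H](C(=O)[O-])CO1
F3 | step 5 | (S)-4-(hydroxymethyl)dihydrofuran-2(3H)-one | O=C1C[C@@H](CO)CO1
F4 | step 5 | (R)-4-(iodomethyl)dihydrofuran-2(3H)-one | O=C1C[C@@H](CI)CO1
F5 | step 5 | 4-bromo-2-methoxyphenol | COc1cc(Br)ccc1O
F6 | step 10 | [(2S,3R,4R)-2-(4-hydroxy-3-methoxyphenyl)-4-(4-hydroxy-3-methoxybenzyl)tetrahydrofuran-3-yl]methyl acrylate (lariciresinol 9'-acrylate) | C=CC(=O)OC[C@H]1[C@@H](Cc2ccc(O)c(OC)c2)CO[C@@H]1c1ccc(O)c(OC)c1
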